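Over a run of 8.0 d, the partner in the south-west flask has a half-life of 0.71 d by its own decay.

    partner → decomposed reagent (k1 = 0.0407 h⁻¹)
    substrate + partner → target (k2 = 0.0732 L mol⁻¹ h⁻¹)
    substrate + target → side product B (k3 = 0.0115 L mol⁻¹ h⁻¹)
    2 substrate → side product A (k4 = 0.0230 L mol⁻¹ h⁻¹)

| flask | substrate | partner | time | remark |
|---|---|---|---|---|
| west | 0.50 M (fed, over 5.0 d) | 0.250 M | 8.0 d | all else is in the flask from the start; the feed brings no volume worth counting |
| south-west | 0.50 M | 0.250 M | 8.0 d | everything together at the start |
| north-east | 0.50 M | 0.250 M (fed, over 5.0 d) | 8.0 d | all else is in the flask from the start; the feed brings no volume worth counting |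

- percentages count the substrate that a species holds: one side product A or side product B counts as two
- where a step has two of a species, its rate is k times that concentration squared, and two are used at each turn
- run time (west): 8.0 d

- which flask leads in amount of target, in percent of the substrate charged ("all alike" within 1.5 percentage points) (west / south-west / north-east / all alike)
- how much target is there at the end, in percent of the substrate charged: west
- how much target is there at the end, in percent of the substrate charged: south-west
- how much target is there at the end, in percent of the substrate charged: north-east

My own reckoning follows the rate of the target-forming step in the south-west flask, where both charges go in at the start. The rate opens at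

r_start = k·c_substrate·c_partner = 0.0732 L mol⁻¹ h⁻¹ × 0.50 M × 0.250 M = 0.00915 M h⁻¹

Two losses slow it, each taken as pseudo-first-order at the starting concentrations. The partner goes by decay and by forming target; the substrate goes by forming target and by dimerisation to side product A:

s_partner = 0.0407 h⁻¹ + 0.0732 L mol⁻¹ h⁻¹ × 0.50 M = 0.0773 h⁻¹

s_substrate = 0.0732 L mol⁻¹ h⁻¹ × 0.250 M + 2 × 0.0230 L mol⁻¹ h⁻¹ × 0.50 M = 0.0413 h⁻¹

The inverse of the sum of these two slowing constants is

τ = 1/(s_partner + s_substrate) = 8.43 h

This τ is the fading time of the rate. Within one τ the partner cuts the rate by a factor 1.92 and the substrate by a factor 1.42. The run lasts 22.8 τ, so the reckoned target, in percent of the substrate charged, is the opening rate held for one τ: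

target made = r_start × τ / c_substrate = 15.4%

This figure counts target made, before the loss of target to side product B, which by itself has a half-life of 5.0 d at the charged substrate, longer than τ. For the fed flasks this reckoning gives no number.

The forecast gives 3.4% for west, 14.5% for south-west and 8.8% for north-east, with south-west leading, on the ground that “target forms only while both are concentrated”. Its south-west figure is target left after a loss; mine is target made.

The simulation gives 3.87% for west, 14.1% for south-west and 10.0% for north-east, so south-west leads.

The south-west flask holds 14.1% target and 10.1% in side product B, which counts two, at 8.00 d, so it has made 19.1%, more than the 15.4% reckoned. The neighbouring flask, south-west with 0.12 M substrate, has a fading time of 13.6 h, longer than τ, and the same reckoning gives 25.0% made, in percent of its own substrate charge. That flask holds 26.2% target and 6.55% in side product B, so it has made 29.5%.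

All constants were set for the occasion; the flask was simulated.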